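One first-order constant cannot carry the gamma run: L, the log of one over the unturned share of the substrate charge, climbs at 0.0712 min⁻¹ over the first 4.6 min and at 0.0172 min⁻¹ from 27 min to 81 min, which is slower.

| flask | substrate | free catalyst | time |
|---|---|---|---|
| theta | 0.600 M | 0.0300 M |  |
| gamma | 1.20 M | 0.0300 M |  |
| eta | 0.600 M | 0.0600 M |  |
| zeta | 0.150 M | 0.0300 M | 81 min |

| run | time / min | [product] / M |
|---|---|---|
| theta run | 4.6 | 0.166 |
| theta run | 14 | 0.297 |
| theta run | 27 | 0.365 |
| theta run | 42 | 0.420 |
| theta run | 61 | 0.461 |
| theta run | 81 | 0.534 |
| gamma run | 4.6 | 0.335 |
| gamma run | 14 | 0.522 |
| gamma run | 27 | 0.634 |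
| gamma run | 42 | 0.779 |
| gamma run | 61 | 0.887 |
| gamma run | 81 | 0.976 |
| eta run | 4.6 | 0.279 |
| eta run | 14 | 0.390 |
| eta run | 27 | 0.407 |
| eta run | 42 | 0.457 |
| eta run | 61 | 0.492 |
| eta run | 81 | 0.510 |

(each reading ± 0.009 M)

- the exponent of [free catalyst] in the starting rate at the charge of the theta run (at the point where two percent of the substrate have become product)
- the exponent of [substrate] in the starting rate at the charge of the theta run (at the point where two percent of the substrate have become product) (one fixed amount of product, the same in the runs compared)
- product in the zeta run at 81 min, as a share of the substrate charged

- Overall: substrate -> product, with free catalyst as catalyst.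
- Constant volume, constant temperature.
- An order is taken over about fifteen percent of the charge, up and down.

I therefore split L into a tail, which I assume grows at that gamma slope in each run, and a burst B, the pseudo-first-order gain while free catalyst lasts, read as L at 27 min minus the tail.

Now take the balance of the free catalyst, the reagent charged in the smaller amount, and suppose its surviving share falls in proportion to itself and to the product share. L gains in proportion to the catalyst charge times that surviving share. While the product share is close to L, the lost share therefore grows with the square of L times substrate charge over catalyst charge. This reckoning then puts the end of the burst near B = W√(catalyst charge/substrate charge), with W the burst constant.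

| run | catalyst per substrate | B | W |
|---|---|---|---|
| theta | 0.0500 | 0.474 | 2.12 |
| gamma | 0.0250 | 0.288 | 1.82 |
| eta | 0.100 | 0.671 | 2.12 |

The gamma burst is smaller than the theta burst at the same catalyst charge, which speaks for a loss tied to product rather than to the clock. With the theta W, the zeta run gets a burst of 0.948, and the tail adds 1.39 by 81 min, so its share is 90.3 %.

The weak link is that single W, so I reforge it and carry the mean burst constant of the table, 2.02. The zeta burst becomes 0.904, and I commit to a share of 89.9 %. The first readings, taken at the same time of 4.6 min and not at equal product, give me as ratios of product exponents of 1.01 in substrate and 0.749 in free catalyst.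

The forecast gives 1 for free catalyst (0.8 to 1.3), 0.9 for substrate (0.7 to 1.1) and 87 % for the zeta run (78 % to 95 %), on the view that “The catalyst seems to die or be choked.” Its catalyst exponent is higher than mine, and its zeta share is lower than mine.

    free catalyst + substrate → product + free catalyst (2.460 M⁻¹ min⁻¹)
    free catalyst + product → spent catalyst + product (0.9960 M⁻¹ min⁻¹)
    substrate → product (0.01644 min⁻¹)

The zeta run gives 91.0 % at 81 min, and the exponents are 1.0 in substrate and 0.82 in free catalyst, against the 1 of the forecast. Where two percent of the theta substrate have turned, the eta run, with 0.0600 M of free catalyst against 0.0300 M in the theta run, goes at 1.8 times the theta rate. Put to the eta run at 81 min, whose own reading at 27 min went into that mean, the mean burst constant and the tail give a share of 86.9 %, and the reading there is 85.0 %.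

The readings stem from a simulated flask for substances that don't exist, noise included.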